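All runs come from a simulation with made-up constants; the scatter is artificial.

# Minutes on a slow start

| flask | Z | J | temperature | remark | time |
|---|---|---|---|---|---|
| dusk | 0.088 M | 0.088 M | 50 °C | run made earlier |  |
| midnight | 0.088 M | 0.044 M | 50 °C | run made earlier |  |
| ash | 0.088 M (fed, over 8.0 min) | 0.0880 M |  | the addition at 30 °C, then warmed to 50 °C; the feed brings no volume worth counting | 12 min |
| larch | 0.088 M | 0.0880 M (fed, over 8.0 min) | 50 °C | all else is in the flask from the start; the feed brings no volume worth counting | 12 min |
| maple | 0.088 M | 0.0880 M |  | everything together at the start at 30 °C, warmed to 50 °C at 8.0 min | 12 min |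
| birch | 0.088 M | 0.0880 M | 50 °C | everything together at the start | 12 min |

- dusk (time / min: G / %): 0.500: 1.9; 0.833: 0; 1.33: 2.3; 2.00: 3.7; 3.00: 19.5; 5.00: 66.3; 8.00: 86.2
- midnight (time / s: G / %): 10.0: 0.8; 12.0: 0; 20.0: 0.6; 30.0: 0; 40.0: 0.5; 60.0: 2.2; 80.0: 1.1

(standard deviation of a reading: 1 percentage point)

- on the list of suspects stand: Z + J + D -> G + 2 D; Z + J -> G + D
- the earlier runs do not show what temperature does; that part of a forecast is a guess

- the flask that comes out highest in amount of G, in percent of the Z charged, or "all alike" when all lie within 1.5 percentage points (ash / larch / maple / birch / all alike)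
- G at the end, in percent of the Z charged, ash
- G at the end, in percent of the Z charged, larch
- G at the end, in percent of the Z charged, maple
- G at the end, in percent of the Z charged, birch

Slowness opened the meeting: the dusk run showed G at only 3.7 % after 2.00 min, yet 66.3 % at 5.00 min. The chair argued that this is autocatalysis, with Z + J + D making more D, while Z + J merely seeds it.

Since that rate follows Z times J times D, a colleague proposed a clock: minutes at 50 °C, each counted by the share of the fed species already in the flask. A steady feed averages half a share, so larch reaches 8.00 min on this clock time, and its G should match the dusk reading at that time, 86.2 %.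

Another member objected that the runs show nothing about temperature. The meeting therefore guessed that a cold minute counts 0.250 of a warm one. That gives maple 6.00 min and ash 5.00 min. Ash thus reads the dusk value 66.3 %, and maple lies between that and larch.

Birch has the dusk recipe but runs past its readings. With equal charges and D near its ceiling, the meeting took the rate to follow the square of the share of Z left, so that the reciprocal of that share climbs in a straight line; drawn through the last two dusk readings, that line gives G of 92.3 %. Birch's 12 min on the clock is longer than any other flask's, so the meeting put it highest.

The forecast named birch, with ash 65 %, larch 86 %, maple 76 % and birch 93 %, concluding “Birch comes out highest”.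

The flasks gave ash 69.0 %, larch 86.8 %, maple 80.4 % and birch 93.2 %, so birch is highest.

    Z + J + D → G + 2 D (k = 4.20 M⁻² s⁻¹, Ea = 46.0 kJ mol⁻¹)
    Z + J → G + D (k = 3.20 × 10⁻⁴ M⁻¹ s⁻¹, Ea = 58.0 kJ mol⁻¹)
    (constants at 50 °C)

Now the clock can be run on a neighbour: birch unchanged except that it stands at 25 °C. Reckoned with the activation energy of the D-assisted step, each minute there counts 0.238 of a minute at 50 °C. This flask's 12 min therefore reads 2.86 min on the clock, less than the 8.00 min of larch. That time falls between the dusk readings at 2.00 min and 3.00 min, which were 3.7 % and 19.5 %. The 25 °C flask gives G 12.0 %, with Z 88.0 % remaining.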